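The runs were generated by integration for substances that don't exist, and the scatter is random.

The smallest charge comes first: the dawn and autumn flasks, each with 0.100 M of L and 0.00600 M of the catalyst Z. Taking the mean of their readings from 53 h on, I read a plateau of E of 0.0397 M, which is 39.7 % of their L. The spring flask, with twice the L and the same Z, levelled at 0.0569 M, or 28.5 % of its L.

| flask | L | Z | time |
|---|---|---|---|
| spring | 0.200 M | 0.00600 M |  |
| dawn | 0.100 M | 0.00600 M |  |
| autumn | 0.100 M | 0.00600 M |  |
| summer | 0.100 M | 0.00300 M | 74 h |

| run | time / h | [E] / M |
|---|---|---|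
| spring run | 11 | 0.0401 |
| spring run | 21 | 0.0473 |
| spring run | 32 | 0.0549 |
| spring run | 42 | 0.0538 |
| spring run | 53 | 0.0573 |
| spring run | 63 | 0.0570 |
| spring run | 74 | 0.0565 |
| dawn run | 11 | 0.0289 |
| dawn run | 21 | 0.0341 |
| dawn run | 32 | 0.0362 |
| dawn run | 42 | 0.0381 |
| dawn run | 53 | 0.0389 |
| dawn run | 63 | 0.0408 |
| dawn run | 74 | 0.0396 |
| autumn run | 11 | 0.0272 |
| autumn run | 21 | 0.0336 |
| autumn run | 32 | 0.0370 |
| autumn run | 42 | 0.0406 |
| autumn run | 53 | 0.0397 |
| autumn run | 63 | 0.0390 |
| autumn run | 74 | 0.0402 |

(standard deviation of a reading: 0.001 M)

- Overall: L -> E, with Z as catalyst.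
- Constant volume, constant temperature.
- What is held in complexes is read along with the free species.
- An order is taken over about fifteen percent of the charge, up and down.

- how the opening rate goes with [L] round the charge of the spring run: the exponent of the rate at two percent of L gone to E (one fixed amount of E, the same in the runs compared)
- E in the summer run at 74 h, as a share of the L charged

With P the plateau and E the reading at time t, I reckoned:

τ = t / ln(P / (P − E))

dawn and autumn, at 11 h: τ = 8.97 h

spring, at 11 h: τ = 9.03 h

This working window, the time constant of the rise to the plateau, held while L doubled, so I froze it.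

The ladder then ran as follows. The window came first, with E rising. Next came the time the opening rate r = P/τ would need to turn the whole charge: 22.6 h in dawn and 31.7 h in spring. The window is shorter than either, which says again that each plateau lay below its charge. Last came the run itself, 74 h long, whose late readings lay flat within the scatter.

r = 0.00442 M/h (dawn), 0.00631 M/h (spring)

n = ln(r_spring / r_dawn) / ln(L_spring / L_dawn) = 0.511

I took this for the spring exponent, though it is averaged over a doubling. The earlier runs held Z at 0.00600 M, so the power of Z stayed open. With τ frozen and half the Z, the first power gives 19.8 % in summer and the second gives 9.92 %. That bracket was my commitment.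

The forecast stood at 0.33 (0.22 to 0.45) and 21.5 % (19.5 % to 24.5 %), “assuming rate and A scale with Z”. My exponent is higher, and my bracket reaches lower.

    Z + L ⇌ ZL, settled at all times (2.040 /M)
    ZL + Z → E + 2 Z (990.0 /M/h)
    2 Z → 2 Gy (3.888 /M/h)
    2 L → Vo (0.4896 /M/h)

The flask gave an exponent of 0.49 and, in summer at 74 h, E at 16.2 % of the L charged. In the scheme, Z enters the step that makes E twice, once bound in ZL and once free. Put to use once more in the dawn run, the window of 8.97 h and the plateau of 0.0397 M place E at a quarter of the L charged at 8.91 h, and the flask gave 9.33 h.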